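**Plan**

- Enabling feature: the γ-lactone (C19, O, C10, C5, C4) shares the C5–C10 bond with ring B and C4, C5, C10 with ring A. A 2-methylbutenolide already bonded to C10 can therefore accept C6 at C5 and then donate from C4 to C3.
- Cuts, in retrosynthetic order: the C2 hydroxyl and the C3 carbinol; C3–C4 and C5–C6 together (aldol and Michael); C4=C5 (metathesis); C10–O and C10–C1 (acylation, Grignard); C9–C10 (aldol); C13–C16 (vinyl radical); C8–C6 (Ireland–Claisen).
- Forward order: ring C is the starting cyclohexenone; ring D closes by 5-exo radical cyclization; the butenolide is assembled on C9 of the CD bicycle; rings B and A close in one operation; ring A is oxygenated last.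
- Stereochemistry: one catalytic CBS reduction sets a carbinol whose configuration passes to C8 by Ireland–Claisen transfer. C13 follows by bridging, C9 and C11 from exo-face attack on the bicycle, C10 from Felkin–Anh addition, C4 and C5 from the tethers, C6 from the convex face, and C2 and C3 from the lactone-shielded ring A.

Key step: step 18

Remark: gibberellane numbering is applied to all intermediates (ring A C1–C5 and C10; ring B C5, C6, C8, C9, C10; ring C C8, C9, C11–C14; ring D C8, C13–C16; C7 the acid carbon on C6, C17 the methylene on C16, C18 and C19 the methyl and lactone carbonyl on C4). Centres formed as mixtures and erased later (C10 in 21–23, C6 in 32–34, C3 in 37) are drawn as one epimer.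

**Route**

Step 1
Reactants: 1 cyclohex-2-en-1-one; 2 2,3-dibromoprop-1-ene
Product: 4 rac-1-(2-bromoprop-2-en-1-yl)cyclohex-2-en-1-ol, via (2-bromoprop-2-en-1-yl)zinc bromide 3 (not isolated)
Conditions: Zn dust, THF/sat. aq. NH4Cl, 0 °C to rt
Reagents that add atoms: none
Why: Barbier allylation, in which the allylzinc species made in the flask adds 1,2 to the enone carbonyl; the racemic carbinol centre is removed in step 2.

Step 2
Reactants: 4 rac-1-(2-bromoprop-2-en-1-yl)cyclohex-2-en-1-ol
Product: 5 3-(2-bromoprop-2-en-1-yl)cyclohex-2-en-1-one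
Conditions: pyridinium chlorochromate (C5H5NH[CrO3Cl]), 4 Å molecular sieves, CH2Cl2, rt
Reagents that add atoms: pyridinium chlorochromate, [O-][Cr](=O)(=O)Cl.c1cc[nH+]cc1 (supplies the carbonyl oxygen)
Why: Babler–Dauben oxidative 1,3-transposition of the tertiary allylic alcohol through its chromate ester should give the 3-substituted enone, which has no stereocentre.

Step 3
Reactants: 5 3-(2-bromoprop-2-en-1-yl)cyclohex-2-en-1-one
Product: 6 (1R)-3-(2-bromoprop-2-en-1-yl)cyclohex-2-en-1-ol
Conditions: (S)-2-methyl-CBS-oxazaborolidine (0.15 equiv), catecholborane, toluene, −78 °C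
Reagents that add atoms: none
Why: Corey–Bakshi–Shibata reduction, in which the oxazaborolidine–borane complex treats the alkenyl side of the carbonyl as the large group and should deliver hydride to give the (R)-carbinol, the source of all absolute configuration in the route.

Step 4
Reactants: 6 (1R)-3-(2-bromoprop-2-en-1-yl)cyclohex-2-en-1-ol
Product: 7 (1R)-3-(2-bromoprop-2-en-1-yl)cyclohex-2-en-1-yl acetate
Conditions: Ac2O, pyridine, DMAP (cat.), CH2Cl2, 0 °C to rt
Reagents that add atoms: acetic anhydride, CC(=O)OC(C)=O
Why: Routine O-acylation of the secondary allylic alcohol brings in the two carbons that become C6 and C7 and leaves the carbinol centre untouched.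

Step 5
Reactants: 7 (1R)-3-(2-bromoprop-2-en-1-yl)cyclohex-2-en-1-yl acetate
Product: 10 2-[(1R)-1-(2-bromoprop-2-en-1-yl)cyclohex-2-en-1-yl]acetic acid, via trimethylsilyl ketene acetal 8 (not isolated), via trimethylsilyl ester 9 (not isolated)
Conditions: LiN(iPr)2, Me3SiCl, THF, −78 °C; then 65 °C; then 1 M aq. HCl
Reagents that add atoms: none
Why: Ireland–Claisen rearrangement, in which the silyl ketene acetal rearranges suprafacially across the ring allyl unit, so the CH2CO2H arm enters C8 on the face that carried the acetate oxygen and the carbinol configuration is transferred to the quaternary C8.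

Step 6
Reactants: 10 2-[(1R)-1-(2-bromoprop-2-en-1-yl)cyclohex-2-en-1-yl]acetic acid
Product: 12 cis-fused hydroxy lactone (C7 acyl on the C9 oxygen; C11 hydroxyl trans to the lactone oxygen), via epoxy acid 11 (not isolated)
Conditions: 3-chloroperoxybenzoic acid, CH2Cl2, 0 °C to rt; then HClO4 (cat.), THF/H2O, rt
Reagents that add atoms: 3-chloroperoxybenzoic acid, OOC(=O)c1cccc(Cl)c1; water, O
Why: Prilezhaev epoxidation of the only electron-rich alkene followed by acid-promoted opening, in which the epoxide anti to the acid arm is opened at C9 by the carboxyl group (5-exo) and the syn epoxide by water at the less hindered C11 before lactonising, so both faces should converge on one cis-fused lactone with the C11 hydroxyl trans to the C9 oxygen.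

Step 7
Reactants: 12 cis-fused hydroxy lactone
Product: 13 cis-fused keto lactone (C11 ketone next to the acyloxy-bearing C9)
Conditions: Dess–Martin periodinane, NaHCO3, CH2Cl2, rt
Reagents that add atoms: none
Why: Dess–Martin oxidation of the secondary alcohol gives the C11 ketone whose acyloxy neighbour marks C9 for the regiospecific enolate of step 10; no new stereocentre is formed.

Step 8
Reactants: 13 cis-fused keto lactone
Product: 17 enone lactone (C11 ketone; C12=C13), via lithium enolate 14 (not isolated), via phenylselanyl ketone 15 (not isolated), via selenoxide 16 (not isolated)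
Conditions: LiN(SiMe3)2, THF, −78 °C; PhSeCl, −78 °C; then H2O2 (30 %), pyridine, CH2Cl2, 0 °C to rt
Reagents that add atoms: none
Why: α-Selenenylation and selenoxide syn-elimination, in which kinetic deprotonation should take the open C12 methylene instead of the neopentyl, oxygen-bearing C9 methine and the selenoxide can only eliminate towards C13, giving the enone without touching C8 or C9.

Step 9
Reactants: 17 enone lactone
Product: 18 tricyclic keto lactone (16-methylene CD bicycle with C11 ketone; γ-lactone from C7 to the axial C9 oxygen)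
Conditions: Bu3SnH (syringe pump), AIBN (cat.), benzene, 80 °C, 0.01 M
Reagents that add atoms: none
Why: Tin hydride mediated vinyl radical cyclization, in which the C16 radical adds 5-exo-trig to the enone β-carbon C13 and the α-keto radical is reduced at C12; because C15 is anchored on C8 the new C13 centre can only form as the bridgehead of the bicyclo[3.2.1]octane.

Step 10
Reactants: 18 tricyclic keto lactone; 19 acrolein
Product: 22 methyl ester of the C9 aldol adduct (C10 allylic carbinol; C11 ketone), via samarium enolate 20 (not isolated), via hydroxy acid 21 (not isolated)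
Conditions: SmI2 (2.2 equiv), THF, −78 °C; acrolein, −78 °C; 0.1 M aq. HCl; then Me3SiCHN2, toluene/MeOH, 0 °C
Reagents that add atoms: (trimethylsilyl)diazomethane, C[Si](C)(C)C=[N+]=[N-]
Why: SmI2 cleavage of the axial α-acyloxy C9–O bond gives the C9–C11 samarium enolate regiospecifically (samarium Reformatsky-type aldol) and acrolein should add to C9 from the exo face opposite the C15–C16 bridge, which sets C9 with C10 axial; the C10 carbinol is not controlled and is erased in step 12, and the freed C7 acid is methylated.

Step 11
Reactants: 22 methyl ester of the C9 aldol adduct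
Product: 23 11β,10-diol
Conditions: Me4NBH(OAc)3, MeCN/AcOH, −30 °C
Reagents that add atoms: none
Why: Evans–Saksena directed reduction, in which the borohydride bound to the C10 oxygen delivers hydride to the lower (exo) face of C11, the face also open on steric grounds, which should give the axial 11β-alcohol.

Step 12
Reactants: 23 11β,10-diol
Product: 24 vinyl ketone (C10 ketone; free 11β-hydroxyl)
Conditions: MnO2 (excess), CH2Cl2, rt
Reagents that add atoms: none
Why: Allylic oxidation with MnO2 takes only the allylic C10 carbinol and leaves the saturated axial C11 alcohol, and the mixed C10 centre disappears.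

Step 13
Reactants: 24 vinyl ketone
Product: 25 11β-silyl ether of the vinyl ketone
Conditions: TBSOTf, 2,6-lutidine, CH2Cl2, −78 to 0 °C
Reagents that add atoms: tert-butyldimethylsilyl trifluoromethanesulfonate, CC(C)(C)[Si](C)(C)OS(=O)(=O)C(F)(F)F
Why: Silyl triflate silylation is strong enough for the hindered axial hydroxyl, and its weak hindered base should leave the epimerisable C9–H next to the ketone alone.

Step 14
Reactants: 25 11β-silyl ether of the vinyl ketone; 26 2-(2-bromoethyl)-1,3-dioxolane; 27 methacryloyl chloride
Product: 30 C10 methacrylate (tertiary ester carrying the vinyl group and the acetal chain), via Grignard reagent 28 (not isolated), via bromomagnesium alkoxide 29 (not isolated)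
Conditions: Mg, THF, 25 °C (26 to 28); LaCl3·2LiCl, THF, −78 °C, 25 then 28; then methacryloyl chloride, −78 to 0 °C
Reagents that add atoms: none
Why: Lanthanide-promoted Grignard 1,2-addition followed by O-acylation of the alkoxide in the flask, in which Felkin–Anh attack anti to the quaternary C8, with the carbonyl oxygen turned under ring C and the vinyl group towards C6, should deliver the chain to the outward face and set C10 as required, while immediate acylation keeps the alkoxide from attacking the C7 ester.

Step 15
Reactants: 30 C10 methacrylate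
Product: 32 6-bromo ester (C6 epimers), via lithium ester enolate 31 (not isolated)
Conditions: LiN(SiMe3)2, THF, −78 °C; N-bromosuccinimide, −78 °C; AcOH quench
Reagents that add atoms: N-bromosuccinimide, O=C1CCC(=O)N1Br
Why: Electrophilic bromination of the enolate of the C7 ester, the only enolisable carbonyl group since the methacrylate has no α-hydrogen; the C6 configuration is not controlled and is lost again in the enolate of step 18.

Step 16
Reactants: 32 6-bromo ester
Product: 33 butenolide acetal
Conditions: second-generation Grubbs catalyst (5 mol %), toluene, 80 °C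
Reagents that add atoms: none
Why: Ring-closing metathesis between the vinyl group and the methacrylate closes the 2-methylbutenolide with loss of ethene; the hindered 1,1-disubstituted C16 methylene should not compete and no stereocentre is touched.

Step 17
Reactants: 33 butenolide acetal
Product: 34 bromo ester butenolide aldehyde (substrate of the key step)
Conditions: PPTS, acetone/H2O, 55 °C
Reagents that add atoms: water, O
Why: Acid-catalysed acetal hydrolysis frees the C3 aldehyde under conditions that should spare the secondary silyl ether, the bromo ester and the butenolide.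

Step 18
Reactants: 34 bromo ester butenolide aldehyde
Product: 37 pentacyclic 3-hydroxy lactone (11β-silyl ether; C7 methyl ester), via samarium ester enolate 35 (not isolated), via samarium lactone enolate 36 (not isolated)
Conditions: SmI2 (2.2 equiv, 0.1 M in THF) added slowly, THF, −78 to −20 °C, 0.005 M; 0.1 M aq. HCl at 0 °C
Reagents that add atoms: none
Why: Proposed new method: two single-electron transfers to the C6–Br bond give the trivalent samarium ester enolate 35 without any base, so the aldehyde is not enolised and, at −78 °C, should not be reduced faster than the activated bromide; 35 adds to C5 of the butenolide and the resulting samarium lactone enolate 36 adds through C4 to the C3 aldehyde. The closest known reactions are SmI2 Reformatsky-type enolate formation from α-bromo esters and base-mediated intramolecular Michael–aldol double cyclizations of ester enolates onto butenolides. Ring B closes by 5-exo-trig conjugate addition and ring A by a 6-(enolexo)-exo-trig aldol. C5 and C4 are dictated by the tethers (C6 reaches C5 only on the butenolide face that carries C9, the aldehyde reaches C4 only on the face that carries C1), so both follow from C10; C6 should place its ester on the convex face trans to the C4–C5 bond and can be equilibrated, and the C3 carbinol is neither controlled nor needed. The step needs conjugate addition to win over direct Reformatsky attack on the aldehyde, which five-membered against seven-membered ring formation and the fixed cis disposition of the C8 and C9 arms on the CD bicycle should secure.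

Step 19
Reactants: 37 pentacyclic 3-hydroxy lactone
Product: 38 3-ketone
Conditions: Dess–Martin periodinane, NaHCO3, CH2Cl2, rt
Reagents that add atoms: none
Why: Dess–Martin oxidation turns either C3 carbinol epimer into the ketone, which is flanked by the quaternary C4 and can enolise only towards C2.

Step 20
Reactants: 38 3-ketone
Product: 40 2β-hydroxy 3-ketone, via potassium enolate 39 (not isolated)
Conditions: KN(SiMe3)2, THF, −78 °C; 2-(benzenesulfonyl)-3-phenyloxaziridine, −78 °C; AcOH quench
Reagents that add atoms: 2-(benzenesulfonyl)-3-phenyloxaziridine, O=S(=O)(c1ccccc1)N1OC1c1ccccc1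
Why: Davis enolate hydroxylation, in which the C2–C3 enolate should be attacked from the β face opposite the lactone bridge, placing the new hydroxyl 2β (equatorial).

Step 21
Reactants: 40 2β-hydroxy 3-ketone
Product: 41 2β,3β-diol (11β-silyl ether; methyl ester)
Conditions: LiBH(sBu)3, THF, −78 °C; AcOH quench
Reagents that add atoms: none
Why: The bulky trialkylborohydride should attack the C3 ketone along the equatorial trajectory and avoid the axial path past H1β and H5β, giving the axial 3β-alcohol cis to the 2β-hydroxyl.

Step 22
Reactants: 41 2β,3β-diol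
Product: 42 2β,3β,11β-triol methyl ester
Conditions: HF·pyridine, THF/pyridine, 0 °C to rt
Reagents that add atoms: none
Why: Acidic fluoride desilylation removes the hindered C11 silyl ether without base, so the β-hydroxy lactone should not epimerise at C3 by retro-aldol opening.

Step 23
Reactants: 42 2β,3β,11β-triol methyl ester
Product: 43 CNP0322347.1 (2β,3β,11β-trihydroxy 19,10-lactone 7-acid)
Conditions: NaSEt, DMF, rt to 40 °C; then dilute aq. HCl to pH 3
Reagents that add atoms: none
Why: SN2 demethylation of the hindered C7 methyl ester by thiolate at the methyl carbon avoids acyl attack and hydroxide, the conditions under which the lactone opens and C3 epimerises.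

**Compound list**

1 | cyclohex-2-en-1-one | O=C1C=CCCC1 | starting material
2 | 2,3-dibromoprop-1-ene | C=C(Br)CBr | starting material
3 | (2-bromoprop-2-en-1-yl)zinc bromide (not isolated) | C=C(Br)C[Zn]Br | intermediate
4 | rac-1-(2-bromoprop-2-en-1-yl)cyclohex-2-en-1-ol | OC1(CC(Br)=C)C=CCCC1 | intermediate
5 | 3-(2-bromoprop-2-en-1-yl)cyclohex-2-en-1-one | O=C1C=C(CC(Br)=C)CCC1 | intermediate
6 | (1R)-3-(2-bromoprop-2-en-1-yl)cyclohex-2-en-1-ol | O[C@H]1C=C(CC(Br)=C)CCC1 | intermediate
7 | (1R)-3-(2-bromoprop-2-en-1-yl)cyclohex-2-en-1-yl acetate | CC(=O)O[C@H]1C=C(CC(Br)=C)CCC1 | intermediate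
8 | trimethylsilyl ketene acetal of 7 (not isolated) | C=C(O[Si](C)(C)C)O[C@H]1C=C(CC(Br)=C)CCC1 | intermediate
9 | trimethylsilyl ester of 10 (not isolated) | C[Si](C)(C)OC(=O)C[C@]1(CC(Br)=C)C=CCCC1 | intermediate
10 | 2-[(1R)-1-(2-bromoprop-2-en-1-yl)cyclohex-2-en-1-yl]acetic acid (C8 quaternary; ring alkene C9=C11) | OC(=O)C[C@]1(CC(Br)=C)C=CCCC1 | intermediate
11 | 9,11-epoxide of 10, both epoxide faces (not isolated) | OC(=O)C[C@]1(CC(Br)=C)C2OC2CCC1 | intermediate
12 | cis-fused hydroxy lactone: γ-lactone from C7 to the C9 oxygen, C11 hydroxyl trans to that oxygen, 2-bromoallyl on C8 | O=C1C[C@@]2(CC(Br)=C)CCC[C@H](O)[C@H]2O1 | intermediate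
13 | cis-fused keto lactone (C11 ketone) | O=C1C[C@@]2(CC(Br)=C)CCCC(=O)[C@H]2O1 | intermediate
14 | lithium C11–C12 enolate of 13 (not isolated) | O=C1C[C@@]2(CC(Br)=C)CCC=C(O[Li])[C@H]2O1 | intermediate
15 | 12-phenylselanyl ketone, C12 epimers (not isolated) | O=C1C[C@@]2(CC(Br)=C)CCC([Se]c3ccccc3)C(=O)[C@H]2O1 | intermediate
16 | selenoxide of 15 (not isolated) | O=C1C[C@@]2(CC(Br)=C)CCC([Se](=O)c3ccccc3)C(=O)[C@H]2O1 | intermediate
17 | enone lactone (C11 ketone, C12=C13, cis-fused C7–O–C9 lactone) | O=C1C[C@@]2(CC(Br)=C)CC=CC(=O)[C@H]2O1 | intermediate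
18 | tricyclic keto lactone: 16-methylene bicyclo[3.2.1]octane (rings C and D) with C11 ketone and γ-lactone from C7 to the axial, exo C9 oxygen | C=C1C[C@]23C[C@H]1CC(=O)[C@H]2OC(=O)C3 | intermediate
19 | acrolein (prop-2-enal) | C=CC=O | starting material
20 | bis(diiodosamarium) C9–C11 enolate and C7 carboxylate (not isolated) | C=C1C[C@]2(CC(=O)O[Sm](I)I)C[C@H]1CC(O[Sm](I)I)=C2 | intermediate
21 | hydroxy acid: C9 aldol adduct with C10 axial on the exo face, C10 carbinol epimers, one drawn (not isolated) | C=C1C[C@]2(CC(=O)O)C[C@H]1CC(=O)[C@H]2[C@@H](O)C=C | intermediate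
22 | methyl ester of 21 | C=C1C[C@]2(CC(=O)OC)C[C@H]1CC(=O)[C@H]2[C@@H](O)C=C | intermediate
23 | 11β,10-diol (C11 hydroxyl axial, syn to the C15–C16 bridge) | C=C1C[C@]2(CC(=O)OC)C[C@H]1C[C@H](O)[C@H]2[C@@H](O)C=C | intermediate
24 | vinyl ketone (C10 ketone on axial C9 substituent, free 11β-hydroxyl) | C=C1C[C@]2(CC(=O)OC)C[C@H]1C[C@H](O)[C@H]2C(=O)C=C | intermediate
25 | 11β-tert-butyldimethylsilyl ether of 24 | C=C1C[C@]2(CC(=O)OC)C[C@H]1C[C@H](O[Si](C)(C)C(C)(C)C)[C@H]2C(=O)C=C | intermediate
26 | 2-(2-bromoethyl)-1,3-dioxolane | BrCCC1OCCO1 | starting material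
27 | methacryloyl chloride (2-methylprop-2-enoyl chloride) | C=C(C)C(Cl)=O | starting material
28 | [2-(1,3-dioxolan-2-yl)ethyl]magnesium bromide (not isolated) | Br[Mg]CCC1OCCO1 | intermediate
29 | bromomagnesium C10 alkoxide (not isolated) | C=C1C[C@]2(CC(=O)OC)C[C@H]1C[C@H](O[Si](C)(C)C(C)(C)C)[C@H]2[C@@](O[Mg]Br)(C=C)CCC1OCCO1 | intermediate
30 | C10 methacrylate: tertiary ester at C10 carrying vinyl (C5) and the 2-(1,3-dioxolan-2-yl)ethyl chain (C1–C3) | C=C1C[C@]2(CC(=O)OC)C[C@H]1C[C@H](O[Si](C)(C)C(C)(C)C)[C@H]2[C@@](OC(=O)C(C)=C)(C=C)CCC1OCCO1 | intermediate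
31 | lithium enolate of the C7 methyl ester of 30 (not isolated) | C=C1C[C@]2(C=C(O[Li])OC)C[C@H]1C[C@H](O[Si](C)(C)C(C)(C)C)[C@H]2[C@@](OC(=O)C(C)=C)(C=C)CCC1OCCO1 | intermediate
32 | 6-bromo ester of 30, C6 epimers, one drawn | C=C1C[C@]2([C@H](Br)C(=O)OC)C[C@H]1C[C@H](O[Si](C)(C)C(C)(C)C)[C@H]2[C@@](OC(=O)C(C)=C)(C=C)CCC1OCCO1 | intermediate
33 | butenolide acetal: 2-methylbutenolide with quaternary C10 on C9, acetal chain, 6-bromo ester | C=C1C[C@]2([C@H](Br)C(=O)OC)C[C@H]1C[C@H](O[Si](C)(C)C(C)(C)C)[C@H]2[C@]1(OC(=O)C(C)=C1)CCC1OCCO1 | intermediate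
34 | key step substrate: CD bicycle with bromo ester arm on C8, 2-methylbutenolide on C9 whose C10 bears the 3-oxopropyl chain, 11β-silyl ether | C=C1C[C@]2([C@H](Br)C(=O)OC)C[C@H]1C[C@H](O[Si](C)(C)C(C)(C)C)[C@H]2[C@]1(OC(=O)C(C)=C1)CCC=O | intermediate
35 | diiodosamarium enolate of the C7 ester (not isolated) | C=C1C[C@]2(C=C(O[Sm](I)I)OC)C[C@H]1C[C@H](O[Si](C)(C)C(C)(C)C)[C@H]2[C@]1(OC(=O)C(C)=C1)CCC=O | intermediate
36 | diiodosamarium C4–C19 lactone enolate with ring B closed (not isolated) | C=C1C[C@]23C[C@H]1C[C@H](O[Si](C)(C)C(C)(C)C)[C@H]2[C@@]1(CCC=O)OC(O[Sm](I)I)=C(C)[C@H]1[C@@H]3C(=O)OC | intermediate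
37 | pentacyclic 3-hydroxy 19,10-lactone, 11β-silyl ether, C7 methyl ester (3β drawn; either C3 epimer serves) | C=C1C[C@]23C[C@H]1C[C@H](O[Si](C)(C)C(C)(C)C)[C@H]2[C@@]12CC[C@H](O)[C@@](C)(C(=O)O1)[C@H]2[C@@H]3C(=O)OC | intermediate
38 | 3-ketone of 37 | C=C1C[C@]23C[C@H]1C[C@H](O[Si](C)(C)C(C)(C)C)[C@H]2[C@@]12CCC(=O)[C@@](C)(C(=O)O1)[C@H]2[C@@H]3C(=O)OC | intermediate
39 | potassium C2–C3 enolate of 38 (not isolated) | C=C1C[C@]23C[C@H]1C[C@H](O[Si](C)(C)C(C)(C)C)[C@H]2[C@@]12CC=C(O[K])[C@@](C)(C(=O)O1)[C@H]2[C@@H]3C(=O)OC | intermediate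
40 | 2β-hydroxy 3-ketone | C=C1C[C@]23C[C@H]1C[C@H](O[Si](C)(C)C(C)(C)C)[C@H]2[C@@]12C[C@H](O)C(=O)[C@@](C)(C(=O)O1)[C@H]2[C@@H]3C(=O)OC | intermediate
41 | 2β,3β-diol, 11β-silyl ether, C7 methyl ester | C=C1C[C@]23C[C@H]1C[C@H](O[Si](C)(C)C(C)(C)C)[C@H]2[C@@]12C[C@H](O)[C@H](O)[C@@](C)(C(=O)O1)[C@H]2[C@@H]3C(=O)OC | intermediate
42 | 2β,3β,11β-triol, C7 methyl ester | C=C1C[C@]23C[C@H]1C[C@H](O)[C@H]2[C@@]12C[C@H](O)[C@H](O)[C@@](C)(C(=O)O1)[C@H]2[C@@H]3C(=O)OC | intermediate
43 | CNP0322347.1: 2β,3β,11β-trihydroxy-16-methylene gibberellane 19,10-lactone 7-oic acid | C=C1C[C@]23C[C@H]1C[C@H](O)[C@H]2[C@@]12C[C@H](O)[C@H](O)[C@@](C)(C(=O)O1)[C@H]2[C@@H]3C(=O)O | target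

**Step count and risks**

Total step count: 23. Longest linear sequence: 23 steps from 1; 19 enters in step 10 and 26 and 27 in step 14.

Steps most likely to fail:

1. Step 18. The samarium ester enolate may attack the aldehyde directly (Reformatsky closure of a seven-membered ring), the aldehyde may undergo ketyl or pinacol reduction, or the butenolide may be reduced before the C5–C6 bond forms. The fallback uses known chemistry and runs the two ring closures one after the other with the aldehyde masked. It sets out from 30. Ring-closing metathesis with the second-generation Grubbs catalyst gives the bromine-free butenolide acetal F1. LiN(SiMe3)2 in THF at −78 °C closes ring B by intramolecular Michael addition of the ester enolate to the butenolide, and protonation gives the tetracyclic saturated lactone acetal F2 (C4 epimers). PPTS in wet acetone frees the lactone aldehyde F3. Catalytic KOtBu in THF/tBuOH at 0 °C then closes ring A by aldol addition of the lactone α-carbon to the aldehyde, the forward direction of the base-induced retro-aldol equilibrium of 3-hydroxy gibberellin lactones. The route is rejoined at 37.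

2. Step 14. The chain may add to the other face of the C10 carbonyl, add in conjugate fashion, or the hindered alkoxide may acylate too slowly. The fallback inverts the pairing, so that the C1–C3 chain is already on the ketone and the vinyl group is delivered last; the same intrinsic facial preference then leads to the required C10 epimer. It sets out from 25. Conjugate addition of 2-lithio-1,3-dithiane (THF/HMPA, −78 °C) to the vinyl ketone gives the dithianylethyl ketone F5. Vinylmagnesium bromide with LaCl3·2LiCl, then methacryloyl chloride, gives the dithiane methacrylate F6. Bromination as in step 15 gives the dithiane bromo ester F7. MeI and CaCO3 in aqueous MeCN unmask the aldehyde triene F8, and ring-closing metathesis as in step 16 returns the route to 34.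

3. Step 10. The samarium enolate may be protonated before it meets the aldehyde, acrolein may be reduced or polymerised, or the aldolate may undergo retro-aldol loss or epimerise at C9. The fallback stores the enolate regiochemistry in an isolable silyl enol ether and forms the C9–C10 bond under Lewis acid control. It sets out from 18. SmI2 cleavage followed by TBSOTf traps the enolate, and methylation of the acid with Me3SiCHN2 gives the C9–C11 silyl enol ether methyl ester F4. A Mukaiyama aldol addition to acrolein with BF3·OEt2 at −78 °C, again from the exo face, returns the route to 22.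

Further compounds
F1 | step 18 | bromine-free butenolide acetal (CH2CO2Me arm on C8) | C=C1C[C@]2(CC(=O)OC)C[C@H]1C[C@H](O[Si](C)(C)C(C)(C)C)[C@H]2[C@]1(OC(=O)C(C)=C1)CCC1OCCO1
F2 | step 18 | tetracyclic saturated lactone acetal, ring B closed, C4 epimers | C=C1C[C@]23C[C@H]1C[C@H](O[Si](C)(C)C(C)(C)C)[C@H]2[C@@]1(CCC2OCCO2)OC(=O)C(C)[C@H]1[C@@H]3C(=O)OC
F3 | step 18 | tetracyclic lactone aldehyde, C4 epimers | C=C1C[C@]23C[C@H]1C[C@H](O[Si](C)(C)C(C)(C)C)[C@H]2[C@@]1(CCC=O)OC(=O)C(C)[C@H]1[C@@H]3C(=O)OC
F4 | step 10 | C9–C11 tert-butyldimethylsilyl enol ether methyl ester | C=C1C[C@]2(CC(=O)OC)C[C@H]1CC(O[Si](C)(C)C(C)(C)C)=C2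
F5 | step 14 | dithianylethyl ketone (C10 ketone with C1–C3 chain, C3 as 1,3-dithiane) | C=C1C[C@]2(CC(=O)OC)C[C@H]1C[C@H](O[Si](C)(C)C(C)(C)C)[C@H]2C(=O)CCC1SCCCS1
F6 | step 14 | dithiane methacrylate | C=C1C[C@]2(CC(=O)OC)C[C@H]1C[C@H](O[Si](C)(C)C(C)(C)C)[C@H]2[C@@](OC(=O)C(C)=C)(C=C)CCC1SCCCS1
F7 | step 14 | dithiane bromo ester, C6 epimers, one drawn | C=C1C[C@]2([C@H](Br)C(=O)OC)C[C@H]1C[C@H](O[Si](C)(C)C(C)(C)C)[C@H]2[C@@](OC(=O)C(C)=C)(C=C)CCC1SCCCS1
F8 | step 14 | aldehyde triene (methacrylate, vinyl, 3-oxopropyl on C10; bromo ester) | C=C1C[C@]2([C@H](Br)C(=O)OC)C[C@H]1C[C@H](O[Si](C)(C)C(C)(C)C)[C@H]2[C@@](OC(=O)C(C)=C)(C=C)CCC=O
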